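**Strategy.** The route rests on reading the 1-oxa ring of the target, O1–C2(aryl)=C3–C4(=O)–C5(spiro), as a masked tertiary ethynyl carbinol. C5 is a carbinol carbon next to the C4 carbonyl, so C4 and C3 can be the two alkyne carbons, C2 carbon monoxide and the aryl group an aryl iodide. One palladium-catalysed CO/CO2 cascade (carbonylative Sonogashira coupling, carbonate-relayed hydration, cyclodehydration) then builds C2–C3, C2–aryl, the C4 carbonyl and O1–C2, and closes the furanone on a finished cyclopentenone. The precursor is a 5-ethynyl-5-hydroxycyclopentenone whose two quaternary centres come from a catalytic asymmetric aldol ring closure (C6) and a facially controlled acetylide addition to a 1,2-dione (C5).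

Key step: step 7

Remark 1: 3,4-dimethoxyfuran (1) and tert-butyl(4-iodophenoxy)dimethylsilane (11) are taken as commercial.
Remark 2: for the zinc–ProPhenol catalyst in step 3, the ligand antipode that delivers (1S)-7 is the one to be used.
Remark 3: cyclopentenones 7–10 are numbered C1 (carbinol/ester carbon), C2, C3 (methoxy carbons), C4 (enone carbonyl), C5; spiro compounds are numbered as 1-oxaspiro[4.4]nonanes (O1, C2–C4, spiro C5, C6–C9).

**Step 1**
Reactants: 1 3,4-dimethoxyfuran
Product: 5 methyl 3,4-dimethoxy-5-methylfuran-2-carboxylate, via 2-lithio-3,4-dimethoxyfuran 2 (not isolated), via 3,4-dimethoxy-2-methylfuran 3 (not isolated), via 5-lithio-3,4-dimethoxy-2-methylfuran 4 (not isolated)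
Conditions: n-BuLi (1.05 equiv), THF, −78 → 0 °C; MeI (1.0 equiv), −78 °C → rt; n-BuLi (1.1 equiv), −78 → 0 °C; cannulated into ClCO2Me (2 equiv), THF, −78 °C
Reagents that add atoms: iodomethane (CI); methyl chloroformate (COC(=O)Cl); n-butyllithium ([Li]CCCC; its lithium stays only in 2 and 4)
Why: Sequential α-lithiation and electrophilic quench of a furan (first at C2, then at the only remaining α-position) is standard furan metalation chemistry; one equivalent of MeI leaves nothing to consume the second charge of n-BuLi, inverse addition to excess chloroformate prevents double addition, and no stereocentre is formed.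

**Step 2**
Reactants: 5 methyl 3,4-dimethoxy-5-methylfuran-2-carboxylate
Product: 6 methyl (3Z)-3,4-dimethoxy-2,5-dioxohex-3-enoate
Conditions: dimethyldioxirane (1.05 equiv, solution in acetone), CH2Cl2/acetone, −40 → 0 °C; evaporated and used crude
Reagents that add atoms: dimethyldioxirane (CC1(C)OO1)
Why: Oxidative furan ring opening: the dioxirane epoxidises the electron-rich tetrasubstituted furan and the epoxide collapses to the cis-enedione, which fixes the Z geometry and the C(OMe)=C(OMe) pattern between a methyl ketone and an α-keto ester; acetone is the only by-product, so no chromatography is needed.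

**Step 3**
Reactants: 6 methyl (3Z)-3,4-dimethoxy-2,5-dioxohex-3-enoate
Product: 7 methyl (1S)-1-hydroxy-2,3-dimethoxy-4-oxocyclopent-2-ene-1-carboxylate
Conditions: ProPhenol (10 mol%, antipode chosen for the C1 configuration of 7), Et2Zn (20 mol%), 4 Å MS, THF, −20 °C, slow addition of 6
Reagents that add atoms: none
Why: Zinc–ProPhenol-catalysed direct aldol reaction (methyl ketone donor, chelating α-keto ester acceptor), run as the classical 5-(enolexo)-exo-trig closure of a cis-enedione to a 4-hydroxycyclopentenone; the zinc enolate and the zinc-bound keto ester meet inside the chiral dinuclear pocket, which selects the carbonyl face and so sets C1 as S, and the non-nucleophilic catalyst does not exchange the enol ether methoxy groups.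

**Step 4**
Reactants: 7 methyl (1S)-1-hydroxy-2,3-dimethoxy-4-oxocyclopent-2-ene-1-carboxylate
Product: 8 methyl (1S)-1-[(tert-butyldimethylsilyl)oxy]-2,3-dimethoxy-4-oxocyclopent-2-ene-1-carboxylate
Conditions: TBSOTf (1.5 equiv), 2,6-lutidine (2.5 equiv), CH2Cl2, −78 → 0 °C
Reagents that add atoms: tert-butyldimethylsilyl trifluoromethanesulfonate (CC(C)(C)[Si](C)(C)OS(=O)(=O)C(F)(F)F)
Why: Silyl triflate/2,6-lutidine silylation is the standard method for hindered tertiary alcohols; the silyl ether blocks retro-aldol opening in later steps and supplies the shielding group for step 6, and the C1 configuration is untouched.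

**Step 5**
Reactants: 8 methyl (1S)-1-[(tert-butyldimethylsilyl)oxy]-2,3-dimethoxy-4-oxocyclopent-2-ene-1-carboxylate
Product: 9 methyl (1R)-1-[(tert-butyldimethylsilyl)oxy]-2,3-dimethoxy-4,5-dioxocyclopent-2-ene-1-carboxylate
Conditions: SeO2 (1.5 equiv), dry 1,4-dioxane, 90 °C
Reagents that add atoms: selenium dioxide (O=[Se]=O)
Why: Riley oxidation: selenium dioxide converts the only enolisable α-methylene (C5) of the ketone into a carbonyl, as in the oxidation of cyclopentenones to cyclopentene-1,2-diones; the product is a non-enolisable 1,2-dione and the stereocentre is unchanged (the descriptor changes by priority only).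

**Step 6**
Reactants: 9 methyl (1R)-1-[(tert-butyldimethylsilyl)oxy]-2,3-dimethoxy-4,5-dioxocyclopent-2-ene-1-carboxylate
Product: 10 methyl (1S,5R)-1-[(tert-butyldimethylsilyl)oxy]-5-ethynyl-5-hydroxy-2,3-dimethoxy-4-oxocyclopent-2-ene-1-carboxylate
Conditions: HC≡CMgBr (1.3 equiv), THF, −78 °C; cold pH 7 aqueous work-up
Reagents that add atoms: ethynylmagnesium bromide (C#C[Mg]Br)
Why: Acetylide 1,2-addition goes to the C5 ketone because the C4 carbonyl is a deactivated vinylogous ester; by the polar Felkin–Anh model the nucleophile enters anti to the C1–OSi bond, reinforced by the bulk of the silyloxy group, which places the ethynyl group cis to the ester and the new hydroxyl cis to the silyloxy group (5R).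

**Step 7**
Reactants: 10 methyl (1S,5R)-1-[(tert-butyldimethylsilyl)oxy]-5-ethynyl-5-hydroxy-2,3-dimethoxy-4-oxocyclopent-2-ene-1-carboxylate; 11 tert-butyl(4-iodophenoxy)dimethylsilane (1.5 equiv)
Product: 14 methyl (5S,6R)-6-[(tert-butyldimethylsilyl)oxy]-2-{4-[(tert-butyldimethylsilyl)oxy]phenyl}-7,8-dimethoxy-4,9-dioxo-1-oxaspiro[4.4]nona-2,7-diene-6-carboxylate, via hydroxy ynone 12 (not isolated), via alkylidene cyclic carbonate 13 (not isolated)
Conditions: Pd(PPh3)4 (5 mol%), Et3N (3 equiv), CO (10 bar), CO2 (10 bar), MeCN, 90 °C, autoclave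
Reagents that add atoms: carbon monoxide ([C-]#[O+], supplies C2); carbon dioxide (O=C=O, relays the C4 carbonyl oxygen and is returned)
Why: Oxidative addition of 11 to Pd(0), CO insertion and copper-free alkynylation with the terminal alkyne of 10 (carbonylative Sonogashira coupling) give hydroxy ynone 12; its tertiary alkoxide captures CO2 and the carbonate adds 5-exo-dig (oxa-Michael) to the ynone carbon bonded to C5 to give alkylidene carbonate 13, whose decarboxylative opening leaves the C4 carbonyl and frees the C5 alkoxide. The closest known reaction is the palladium-catalysed three-component synthesis of 5-aryl-3(2H)-furanones from tertiary α-ethynyl carbinols, aryl halides and CO under CO2, which is established for carbinols set in rings. The furanone ring closes last, by O1–C2 bond formation: 5-exo-trig attack of the C5 alkoxide on the aryl ketone carbon followed by loss of water, a net isomerisation of 12. No stereocentre is made; C5 and C6 pass through unchanged because no bond at either centre is broken, and the C6 silyl ether together with the weak base prevents retro-aldol cleavage of the C5–C6 bond. The step needs carbonylative rather than direct alkynylation, which CO pressure and the electron-rich aryl–palladium species secure, and oxygen delivery to C4 rather than C3, which the intramolecular carbonate secures; triethylamine cannot displace the enol ether methoxy groups.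

**Step 8**
Reactants: 14 methyl (5S,6R)-6-[(tert-butyldimethylsilyl)oxy]-2-{4-[(tert-butyldimethylsilyl)oxy]phenyl}-7,8-dimethoxy-4,9-dioxo-1-oxaspiro[4.4]nona-2,7-diene-6-carboxylate
Product: 15 methyl (5S,6R)-6-hydroxy-2-(4-hydroxyphenyl)-7,8-dimethoxy-4,9-dioxo-1-oxaspiro[4.4]nona-2,7-diene-6-carboxylate
Conditions: HF·pyridine (excess), pyridine/THF, 0 °C → rt
Reagents that add atoms: none
Why: Fluoride-mediated desilylation with buffered HF·pyridine should remove the aryl and the tertiary silyl ether under non-basic conditions, which avoids retro-aldol cleavage of the tertiary β-hydroxy ketone and leaves both stereocentres untouched.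

**Compound list**
1 | 3,4-dimethoxyfuran | COc1cocc1OC | starting material
2 | 2-lithio-3,4-dimethoxyfuran | [Li]c1occ(OC)c1OC | intermediate
3 | 3,4-dimethoxy-2-methylfuran | Cc1occ(OC)c1OC | intermediate
4 | 5-lithio-3,4-dimethoxy-2-methylfuran | [Li]c1oc(C)c(OC)c1OC | intermediate
5 | methyl 3,4-dimethoxy-5-methylfuran-2-carboxylate | COC(=O)c1oc(C)c(OC)c1OC | intermediate
6 | methyl (3Z)-3,4-dimethoxy-2,5-dioxohex-3-enoate (cis-enedione) | COC(=O)C(=O)/C(OC)=C(OC)\C(C)=O | intermediate
7 | methyl (1S)-1-hydroxy-2,3-dimethoxy-4-oxocyclopent-2-ene-1-carboxylate | COC(=O)[C@@]1(O)C(OC)=C(OC)C(=O)C1 | intermediate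
8 | methyl (1S)-1-[(tert-butyldimethylsilyl)oxy]-2,3-dimethoxy-4-oxocyclopent-2-ene-1-carboxylate | COC(=O)[C@@]1(O[Si](C)(C)C(C)(C)C)C(OC)=C(OC)C(=O)C1 | intermediate
9 | methyl (1R)-1-[(tert-butyldimethylsilyl)oxy]-2,3-dimethoxy-4,5-dioxocyclopent-2-ene-1-carboxylate | COC(=O)[C@@]1(O[Si](C)(C)C(C)(C)C)C(OC)=C(OC)C(=O)C1=O | intermediate
10 | methyl (1S,5R)-1-[(tert-butyldimethylsilyl)oxy]-5-ethynyl-5-hydroxy-2,3-dimethoxy-4-oxocyclopent-2-ene-1-carboxylate (ethynyl cis to the ester, hydroxyl cis to the silyloxy group) | COC(=O)[C@@]1(O[Si](C)(C)C(C)(C)C)C(OC)=C(OC)C(=O)[C@@]1(O)C#C | intermediate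
11 | tert-butyl(4-iodophenoxy)dimethylsilane | CC(C)(C)[Si](C)(C)Oc1ccc(I)cc1 | starting material
12 | methyl (1S,5R)-1-[(tert-butyldimethylsilyl)oxy]-5-(3-{4-[(tert-butyldimethylsilyl)oxy]phenyl}-3-oxoprop-1-yn-1-yl)-5-hydroxy-2,3-dimethoxy-4-oxocyclopent-2-ene-1-carboxylate (hydroxy ynone) | COC(=O)[C@@]1(O[Si](C)(C)C(C)(C)C)C(OC)=C(OC)C(=O)[C@@]1(O)C#CC(=O)c1ccc(O[Si](C)(C)C(C)(C)C)cc1 | intermediate
13 | alkylidene cyclic carbonate: (Z)-4-(2-{4-[(tert-butyldimethylsilyl)oxy]phenyl}-2-oxoethylidene)-1,3-dioxolan-2-one spiro-fused through its C5 to C5 of the cyclopentenone of 10, carbonate oxygen cis to the C1 silyloxy group | COC(=O)[C@@]1(O[Si](C)(C)C(C)(C)C)C(OC)=C(OC)C(=O)[C@]12OC(=O)O/C2=C\C(=O)c1ccc(O[Si](C)(C)C(C)(C)C)cc1 | intermediate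
14 | methyl (5S,6R)-6-[(tert-butyldimethylsilyl)oxy]-2-{4-[(tert-butyldimethylsilyl)oxy]phenyl}-7,8-dimethoxy-4,9-dioxo-1-oxaspiro[4.4]nona-2,7-diene-6-carboxylate | COC(=O)[C@@]1(O[Si](C)(C)C(C)(C)C)C(OC)=C(OC)C(=O)[C@]12OC(c1ccc(O[Si](C)(C)C(C)(C)C)cc1)=CC2=O | intermediate
15 | methyl (5S,6R)-6-hydroxy-2-(4-hydroxyphenyl)-7,8-dimethoxy-4,9-dioxo-1-oxaspiro[4.4]nona-2,7-diene-6-carboxylate | COC(=O)[C@@]1(O)C(OC)=C(OC)C(=O)[C@]12OC(c1ccc(O)cc1)=CC2=O | target

**Totals.** Total step count: 8. Longest linear sequence: 8 steps (1 → 15); 11 enters in step 7.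

**Steps most likely to fail, with fallbacks**

Step 3. The risk is loss of enantiocontrol: the very reactive cis-enedione may cyclise through a base-mediated background pathway, and the constrained intramolecular transition state may not fit the catalyst pocket. The fallback replaces asymmetric catalysis by resolution. It sets out from 6, which is cyclised with catalytic triethylamine in CH2Cl2 to racemic methyl 1-hydroxy-2,3-dimethoxy-4-oxocyclopent-2-ene-1-carboxylate F1. The enantiomers are separated by preparative supercritical-fluid chromatography on a chiral stationary phase, and methyl (1R)-1-hydroxy-2,3-dimethoxy-4-oxocyclopent-2-ene-1-carboxylate F2 is set aside. The (1S)-enantiomer is 7, where the route is rejoined.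

Step 6. The risk is poor or reversed facial selectivity in the attack on the C5 carbonyl, if the ester rather than the silyloxy group dominates the shielding, beside some attack at C4. The fallback sets out from 8 and reverses the order in which the two C5 substituents are introduced, so that an ester-dominated bias works for the route. The lithium enolate of 8 (LiHMDS, THF, −78 °C) is ethynylated with an ethynylbenziodoxolone reagent (TMS-EBX, TBAF, −78 °C) to methyl (1S)-1-[(tert-butyldimethylsilyl)oxy]-5-ethynyl-2,3-dimethoxy-4-oxocyclopent-2-ene-1-carboxylate F3, obtained as C5 epimers that are both usable. The potassium enolate of F3 (KHMDS, THF, −78 °C) is then hydroxylated with 2-(phenylsulfonyl)-3-phenyloxaziridine. The oxidant should enter anti to the ester and give 10, where the route is rejoined.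

Step 7. The risk is that the cascade stalls after the coupling, because the carbonate relay is incomplete, or that the hindered carbinol fragments at the temperature required. The fallback sets out from 10 and 11 and separates coupling, hydration and ring closure. A room-temperature carbonylative Sonogashira coupling (PdCl2(PPh3)2, CuI, Et3N, THF, CO balloon) should give ynone 12, which is isolated. Gold(I)-catalysed conjugate hydration of 12 (Ph3PAuNTf2, wet 1,4-dioxane, rt) should give methyl (1S,5S)-1-[(tert-butyldimethylsilyl)oxy]-5-(3-{4-[(tert-butyldimethylsilyl)oxy]phenyl}-3-oxopropanoyl)-5-hydroxy-2,3-dimethoxy-4-oxocyclopent-2-ene-1-carboxylate F4. Acid-catalysed cyclodehydration of this α′-hydroxy-1,3-diketone (p-TsOH, toluene, rt → 50 °C) should give 14, where the route is rejoined.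

**Further compounds**
F1 | step 3 | racemic methyl 1-hydroxy-2,3-dimethoxy-4-oxocyclopent-2-ene-1-carboxylate | COC(=O)C1(O)C(OC)=C(OC)C(=O)C1
F2 | step 3 | methyl (1R)-1-hydroxy-2,3-dimethoxy-4-oxocyclopent-2-ene-1-carboxylate | COC(=O)[C@]1(O)C(OC)=C(OC)C(=O)C1
F3 | step 6 | methyl (1S)-1-[(tert-butyldimethylsilyl)oxy]-5-ethynyl-2,3-dimethoxy-4-oxocyclopent-2-ene-1-carboxylate (C5 epimers) | COC(=O)[C@@]1(O[Si](C)(C)C(C)(C)C)C(OC)=C(OC)C(=O)C1C#C
F4 | step 7 | methyl (1S,5S)-1-[(tert-butyldimethylsilyl)oxy]-5-(3-{4-[(tert-butyldimethylsilyl)oxy]phenyl}-3-oxopropanoyl)-5-hydroxy-2,3-dimethoxy-4-oxocyclopent-2-ene-1-carboxylate | COC(=O)[C@@]1(O[Si](C)(C)C(C)(C)C)C(OC)=C(OC)C(=O)[C@@]1(O)C(=O)CC(=O)c1ccc(O[Si](C)(C)C(C)(C)C)cc1
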